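All runs are calculated with constants of no real substance; noise was put on by code.

The earlier runs cannot show how many chains a flask holds, but they can show how that count changes from flask to flask.

| flask | free monomer | initiator | remark | time |
|---|---|---|---|---|
| elm | 0.30 M | 8.6 mM | run made earlier |  |
| oak | 0.30 M | 32 mM | run made earlier |  |
| Tuesday's | 0.30 M | 6.0 mM |  | 25 h |
| Friday's | 0.30 M | 25 mM |  | 25 h |
- elm (time / h: monomer in chains / %, free monomer / %): 1.00: 1.4, 98.1; 1.50: 4.6, 95.1; 3.00: 15.1, 84.2; 5.00: 33.2, 67.6; 8.00: 56.3, 43.6; 12.0: 77.0, 22.5
- oak (time / h: monomer in chains / %, free monomer / %): 2.00: 25.7, 74.4; 4.00: 60.6, 40.0; 6.00: 82.4, 18.8; 8.00: 91.6, 7.0; 10.0: 96.5, 3.6; 12.0: 98.2, 1.3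

(scatter of a reading: 0.5 percentage points)
- which of the two ends with the longer chains by the average number of monomer units in a chain (chains begun, living or dead) ("neither" if they lie within 10 %) (Tuesday's / Friday's / neither)
- average number of monomer units in a chain (chains begun, living or dead) at the end, Tuesday's
- average number of monomer units in a chain (chains begun, living or dead) at the end, Friday's
- the average divides the monomer in chains by the number of chains begun, living and dead together
- candidate steps: free monomer + initiator -> living end + monomer in chains; initiator -> spent initiator; free monomer + living end -> monomer in chains + living end; monomer in chains -> over-reaction product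
- the earlier runs do not show the number of chains; that part of a forecast is a guess

Two of us disputed this, taking the average length as monomer in chains over chains begun. The maker of the forecast gives one share of the initiator charge to both flasks, on the ground that “Some initiator is probably wasted”. That view sets the lengths inversely as the charges and gives 90 for Tuesday's and 24 for Friday's, so Tuesday's is longer.

I hold that the share moves, and I read this from the end of each run. Between 8.00 h and 12.0 h the elm run loses 0.165 /h of its remaining free monomer. This late slope, the pseudo-first-order rate once initiation has faded, is the growth constant times the living ends, so slopes compare chain counts although the constant is unknown.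

The oak run reads 0.413 /h between 6.00 h and 10.0 h, and both slopes carry the scatter of their readings. The slope ratio of 2.50 is less than the charge ratio of 3.72, so the slope goes as the charge to the power 0.697. That places Tuesday's at 0.129 /h and Friday's at 0.348 /h. Counting both as fully converted, I expect a length ratio near 2.70, whereas the forecast's is 3.75.

    free monomer + initiator → living end + monomer in chains (k = 7.40 × 10⁻⁵ /M/s)
    initiator → spent initiator (k = 3.00 × 10⁻⁵ /s)
    free monomer + living end → monomer in chains + living end, rate k3*[living end]*[free monomer] (k = 0.0180 /M/s)
    monomer in chains → over-reaction product (k = 4.50 × 10⁻⁸ /s)

The simulation gives 140 for Tuesday's and 53.0 for Friday's, so Tuesday's is longer, by a ratio of 2.64, less than the charge ratio of 4.17. At 25.0 h the living ends stand at 33.3 % of the initiator charge in Tuesday's and at 22.6 % in Friday's, so these two flasks do not share one fraction. Friday's average has moved by 10 % of itself at 21.6 mM below its charge and at 29.4 mM above it. With the growth constant shown, fraction in chains times monomer charge times constant over late slope gives 141 for Tuesday's and 90.5 for elm, stored as 90.2. By 12.5 h Tuesday's initiator stood at 13.3 % of its charge, with living ends at 32.1 % of that charge and 68.0 % of the free monomer in chains. Growth on those ends then left 6.41 % of the free monomer at 25.0 h.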